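**Retrosynthetic overview**
1. Target 21 ⇐ fluoride desilylation of tris-silyl acetate 20 ⇐ acetylation of alcohol 19 ⇐ selective loss of the C3 triethylsilyl group of 18.
2. C6=C7 (E) ⇐ Julia–Kocienski olefination of the C6 phenyltetrazolyl sulfone 14 with 4-(silyloxy)benzaldehyde 16.
3. 14 ⇐ hydroboration/oxidation, Mitsunobu thioetherification and S-oxidation at the terminal alkene of 10.
4. Key C3–C4 bond and the only stereocentre ⇐ asymmetric allylboration of aldehyde 5 (from dihydrocaffeic acid 1) with the allyl fragment of allylmagnesium bromide 6.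
5. No ring is formed; both benzene rings come with starting materials 1 and 15.

Assumption: the SMILES decodes to (3R,6E)-1-(3,4-dihydroxyphenyl)-7-(4-hydroxyphenyl)hept-6-en-3-yl acetate; 1, 6, 15 and (+)-Ipc2BOMe are bought.

Abbreviations: TBS = tert-butyldimethylsilyl, TES = triethylsilyl, Ipc = isopinocampheyl.

**Route**

Step 1
Reactants: 1 3-(3,4-dihydroxyphenyl)propanoic acid
Product: 2 methyl 3-(3,4-dihydroxyphenyl)propanoate
Conditions: MeOH, H2SO4 (cat.), reflux
Reagents that add atoms: methanol, CO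
Why: Fischer esterification converts only the aliphatic acid, since the phenols do not react under acid catalysis.

Step 2
Reactants: 2 methyl 3-(3,4-dihydroxyphenyl)propanoate
Product: 3 methyl 3-[3,4-bis(tert-butyldimethylsilyloxy)phenyl]propanoate
Conditions: TBSCl (2.5 equiv), imidazole (5 equiv), DMF, rt
Reagents that add atoms: tert-butyldimethylsilyl chloride, CC(C)(C)[Si](C)(C)Cl
Why: Imidazole-promoted silylation protects both phenols as ethers that survive hydride, base and oxidants but fall to fluoride at the end.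

Step 3
Reactants: 3 methyl 3-[3,4-bis(tert-butyldimethylsilyloxy)phenyl]propanoate
Product: 4 3-[3,4-bis(tert-butyldimethylsilyloxy)phenyl]propan-1-ol
Conditions: i-Bu2AlH (2.5 equiv), CH2Cl2, −78 → 0 °C; aq. KNaC4H4O6
Reagents that add atoms: none
Why: Hydride reduction of the ester with excess i-Bu2AlH goes cleanly to the primary alcohol and leaves aryl silyl ethers alone, which avoids the aldehyde/alcohol mixtures of a partial reduction.

Step 4
Reactants: 4 3-[3,4-bis(tert-butyldimethylsilyloxy)phenyl]propan-1-ol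
Product: 5 3-[3,4-bis(tert-butyldimethylsilyloxy)phenyl]propanal
Conditions: Dess–Martin periodinane, CH2Cl2, rt
Reagents that add atoms: none
Why: Dess–Martin oxidation stops at the aldehyde under non-basic conditions that do not touch the silyl ethers.

Step 5
Reactants: 5 3-[3,4-bis(tert-butyldimethylsilyloxy)phenyl]propanal, 6 allylmagnesium bromide
Product: 9 (3S)-1-[3,4-bis(tert-butyldimethylsilyloxy)phenyl]hex-5-en-3-ol, via B-allyldiisopinocampheylborane 7 (not isolated), via homoallyl diisopinocampheylborinate 8 (not isolated)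
Conditions: 6, (+)-Ipc2BOMe [from (−)-α-pinene], Et2O, 0 °C → rt; then 5, −78 °C; NaBO3·4H2O, THF/H2O, rt
Reagents that add atoms: none
Why: In this Brown asymmetric allylboration (carbonyl allylation) the allylborane with Ipc groups from (−)-α-pinene adds through a closed chair (Zimmerman–Traxler) transition state to the Re face of the unbranched aldehyde, which sets C3 as S (typically 90–96% ee), and the mild perborate work-up frees the alcohol without the strong base that would strip the aryl silyl ethers.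

Step 6
Reactants: 9 (3S)-1-[3,4-bis(tert-butyldimethylsilyloxy)phenyl]hex-5-en-3-ol
Product: 10 (3S)-1-[3,4-bis(tert-butyldimethylsilyloxy)phenyl]-3-(triethylsilyloxy)hex-5-ene
Conditions: TESCl, imidazole, CH2Cl2, 0 °C → rt
Reagents that add atoms: chlorotriethylsilane, CC[Si](Cl)(CC)CC
Why: Silylation of the carbinol as its triethylsilyl ether gives a group that survives base, peracid and the sulfone anion but is later removed by mild acid without touching the aryl silyl ethers.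

Step 7
Reactants: 10 (3S)-1-[3,4-bis(tert-butyldimethylsilyloxy)phenyl]-3-(triethylsilyloxy)hex-5-ene
Product: 12 (4S)-6-[3,4-bis(tert-butyldimethylsilyloxy)phenyl]-4-(triethylsilyloxy)hexan-1-ol, via B-alkyl-9-borabicyclo[3.3.1]nonane 11 (not isolated)
Conditions: 9-BBN (0.5 M in THF), 0 °C → rt; then NaBO3·4H2O, H2O, rt
Reagents that add atoms: sodium perborate tetrahydrate NaBO3·4H2O (oxygen donor), [Na+].[Na+].O[B-]1(O)OO[B-](O)(O)OO1
Why: Hydroboration–oxidation with the bulky 9-BBN is anti-Markovnikov (>99:1) at the terminal alkene, and the weakly basic perborate oxidation spares the silyl ethers and the stereocentre.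

Step 8
Reactants: 12 (4S)-6-[3,4-bis(tert-butyldimethylsilyloxy)phenyl]-4-(triethylsilyloxy)hexan-1-ol
Product: 13 5-{[(4S)-6-[3,4-bis(tert-butyldimethylsilyloxy)phenyl]-4-(triethylsilyloxy)hexyl]sulfanyl}-1-phenyl-1H-tetrazole
Conditions: 1-phenyl-1H-tetrazole-5-thiol, PPh3, DIAD, THF, 0 °C → rt
Reagents that add atoms: 1-phenyl-1H-tetrazole-5-thiol, SC1=NN=NN1c1ccccc1
Why: Mitsunobu thioetherification of an unhindered primary alcohol with this acidic thiol is fast and S-selective.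

Step 9
Reactants: 13 5-{[(4S)-6-[3,4-bis(tert-butyldimethylsilyloxy)phenyl]-4-(triethylsilyloxy)hexyl]sulfanyl}-1-phenyl-1H-tetrazole
Product: 14 5-{[(4S)-6-[3,4-bis(tert-butyldimethylsilyloxy)phenyl]-4-(triethylsilyloxy)hexyl]sulfonyl}-1-phenyl-1H-tetrazole
Conditions: mCPBA (3 equiv), NaHCO3, CH2Cl2, 0 °C → rt
Reagents that add atoms: 3-chloroperbenzoic acid, OOC(=O)c1cccc(Cl)c1
Why: Peracid S-oxidation takes the sulfide through the sulfoxide to the sulfone, no alkene is present at this stage, and the bicarbonate buffer protects the triethylsilyl ether.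

Step 10
Reactants: 15 4-hydroxybenzaldehyde
Product: 16 4-(tert-butyldimethylsilyloxy)benzaldehyde
Conditions: TBSCl, imidazole, DMF, rt
Reagents that add atoms: tert-butyldimethylsilyl chloride, CC(C)(C)[Si](C)(C)Cl
Why: Phenol silylation masks the acidic OH that would quench the sulfone anion in the next step.

Step 11
Reactants: 14 5-{[(4S)-6-[3,4-bis(tert-butyldimethylsilyloxy)phenyl]-4-(triethylsilyloxy)hexyl]sulfonyl}-1-phenyl-1H-tetrazole, 16 4-(tert-butyldimethylsilyloxy)benzaldehyde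
Product: 18 (3R,6E)-1-[3,4-bis(tert-butyldimethylsilyloxy)phenyl]-7-[4-(tert-butyldimethylsilyloxy)phenyl]-3-(triethylsilyloxy)hept-6-ene, via potassium α-sulfonyl carbanion 17 (not isolated)
Conditions: KN(SiMe3)2, DME, −55 °C; then 16, −55 °C → rt
Reagents that add atoms: none
Why: In this Julia–Kocienski olefination the metalated phenyltetrazolyl sulfone adds to the non-enolisable aryl aldehyde and the adduct collapses by Smiles rearrangement and anti-elimination of SO2 and tetrazolone to the conjugated E-alkene (usually ≥10:1), while the remote C3 centre is untouched (its label changes from S to R only because the CIP ranking of the two chains changes).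

Step 12
Reactants: 18 (3R,6E)-1-[3,4-bis(tert-butyldimethylsilyloxy)phenyl]-7-[4-(tert-butyldimethylsilyloxy)phenyl]-3-(triethylsilyloxy)hept-6-ene
Product: 19 (3R,6E)-1-[3,4-bis(tert-butyldimethylsilyloxy)phenyl]-7-[4-(tert-butyldimethylsilyloxy)phenyl]hept-6-en-3-ol
Conditions: PPTS (cat.), MeOH/CH2Cl2, 0 °C → rt
Reagents that add atoms: none
Why: Acid-catalysed methanolysis removes the secondary alkyl triethylsilyl ether far faster than the aryl tert-butyldimethylsilyl ethers, and the acid is too weak to protonate the styrene.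

Step 13
Reactants: 19 (3R,6E)-1-[3,4-bis(tert-butyldimethylsilyloxy)phenyl]-7-[4-(tert-butyldimethylsilyloxy)phenyl]hept-6-en-3-ol
Product: 20 (3R,6E)-1-[3,4-bis(tert-butyldimethylsilyloxy)phenyl]-7-[4-(tert-butyldimethylsilyloxy)phenyl]hept-6-en-3-yl acetate
Conditions: Ac2O, pyridine, DMAP (cat.), CH2Cl2, rt
Reagents that add atoms: acetic anhydride, CC(=O)OC(C)=O
Why: DMAP-catalysed acylation esterifies the only free hydroxyl with retention at C3.

Step 14
Reactants: 20 (3R,6E)-1-[3,4-bis(tert-butyldimethylsilyloxy)phenyl]-7-[4-(tert-butyldimethylsilyloxy)phenyl]hept-6-en-3-yl acetate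
Product: 21 (3R,6E)-1-(3,4-dihydroxyphenyl)-7-(4-hydroxyphenyl)hept-6-en-3-yl acetate
Conditions: Bu4NF/AcOH (1:1, 3.5 equiv), THF, 0 °C, degassed
Reagents that add atoms: none
Why: Fluoride-mediated desilylation cleaves the three aryl silyl ethers quickly, and the acetic acid buffer keeps the phenols protonated so the secondary acetate is neither cleaved nor transferred and the catechol is not air-oxidised.

**Compound list**

1 | 3-(3,4-dihydroxyphenyl)propanoic acid (dihydrocaffeic acid) | OC(=O)CCc1ccc(O)c(O)c1 | starting material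
2 | methyl 3-(3,4-dihydroxyphenyl)propanoate | COC(=O)CCc1ccc(O)c(O)c1 | intermediate
3 | methyl 3-[3,4-bis(tert-butyldimethylsilyloxy)phenyl]propanoate | COC(=O)CCc1ccc(O[Si](C)(C)C(C)(C)C)c(O[Si](C)(C)C(C)(C)C)c1 | intermediate
4 | 3-[3,4-bis(tert-butyldimethylsilyloxy)phenyl]propan-1-ol | OCCCc1ccc(O[Si](C)(C)C(C)(C)C)c(O[Si](C)(C)C(C)(C)C)c1 | intermediate
5 | 3-[3,4-bis(tert-butyldimethylsilyloxy)phenyl]propanal | O=CCCc1ccc(O[Si](C)(C)C(C)(C)C)c(O[Si](C)(C)C(C)(C)C)c1 | intermediate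
6 | allylmagnesium bromide | C=CC[Mg]Br | starting material
7 | B-allyldiisopinocampheylborane, both Ipc groups from (−)-α-pinene | C=CCB([C@H]1C[C@H]2C[C@@H]([C@@H]1C)C2(C)C)[C@H]1C[C@H]2C[C@@H]([C@@H]1C)C2(C)C | intermediate
8 | (3S)-1-[3,4-bis(tert-butyldimethylsilyloxy)phenyl]hex-5-en-3-yl diisopinocampheylborinate | B([C@H]1C[C@H]2C[C@@H]([C@@H]1C)C2(C)C)([C@H]1C[C@H]2C[C@@H]([C@@H]1C)C2(C)C)O[C@H](CC=C)CCc1ccc(O[Si](C)(C)C(C)(C)C)c(O[Si](C)(C)C(C)(C)C)c1 | intermediate
9 | (3S)-1-[3,4-bis(tert-butyldimethylsilyloxy)phenyl]hex-5-en-3-ol | O[C@H](CC=C)CCc1ccc(O[Si](C)(C)C(C)(C)C)c(O[Si](C)(C)C(C)(C)C)c1 | intermediate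
10 | (3S)-1-[3,4-bis(tert-butyldimethylsilyloxy)phenyl]-3-(triethylsilyloxy)hex-5-ene | CC[Si](CC)(CC)O[C@H](CC=C)CCc1ccc(O[Si](C)(C)C(C)(C)C)c(O[Si](C)(C)C(C)(C)C)c1 | intermediate
11 | 9-{(4R)-6-[3,4-bis(tert-butyldimethylsilyloxy)phenyl]-4-(triethylsilyloxy)hexyl}-9-borabicyclo[3.3.1]nonane | CC[Si](CC)(CC)O[C@H](CCCB1C2CCCC1CCC2)CCc1ccc(O[Si](C)(C)C(C)(C)C)c(O[Si](C)(C)C(C)(C)C)c1 | intermediate
12 | (4S)-6-[3,4-bis(tert-butyldimethylsilyloxy)phenyl]-4-(triethylsilyloxy)hexan-1-ol | CC[Si](CC)(CC)O[C@H](CCCO)CCc1ccc(O[Si](C)(C)C(C)(C)C)c(O[Si](C)(C)C(C)(C)C)c1 | intermediate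
13 | 5-{[(4S)-6-[3,4-bis(tert-butyldimethylsilyloxy)phenyl]-4-(triethylsilyloxy)hexyl]sulfanyl}-1-phenyl-1H-tetrazole | CC[Si](CC)(CC)O[C@H](CCCSC1=NN=NN1c1ccccc1)CCc1ccc(O[Si](C)(C)C(C)(C)C)c(O[Si](C)(C)C(C)(C)C)c1 | intermediate
14 | 5-{[(4S)-6-[3,4-bis(tert-butyldimethylsilyloxy)phenyl]-4-(triethylsilyloxy)hexyl]sulfonyl}-1-phenyl-1H-tetrazole | CC[Si](CC)(CC)O[C@H](CCCS(=O)(=O)C1=NN=NN1c1ccccc1)CCc1ccc(O[Si](C)(C)C(C)(C)C)c(O[Si](C)(C)C(C)(C)C)c1 | intermediate
15 | 4-hydroxybenzaldehyde | O=Cc1ccc(O)cc1 | starting material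
16 | 4-(tert-butyldimethylsilyloxy)benzaldehyde | O=Cc1ccc(O[Si](C)(C)C(C)(C)C)cc1 | intermediate
17 | potassium (4S)-6-[3,4-bis(tert-butyldimethylsilyloxy)phenyl]-1-[(1-phenyl-1H-tetrazol-5-yl)sulfonyl]-4-(triethylsilyloxy)hexan-1-ide | [K+].CC[Si](CC)(CC)O[C@H](CC[CH-]S(=O)(=O)C1=NN=NN1c1ccccc1)CCc1ccc(O[Si](C)(C)C(C)(C)C)c(O[Si](C)(C)C(C)(C)C)c1 | intermediate
18 | (3R,6E)-1-[3,4-bis(tert-butyldimethylsilyloxy)phenyl]-7-[4-(tert-butyldimethylsilyloxy)phenyl]-3-(triethylsilyloxy)hept-6-ene | CC[Si](CC)(CC)O[C@H](CC/C=C/c1ccc(O[Si](C)(C)C(C)(C)C)cc1)CCc1ccc(O[Si](C)(C)C(C)(C)C)c(O[Si](C)(C)C(C)(C)C)c1 | intermediate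
19 | (3R,6E)-1-[3,4-bis(tert-butyldimethylsilyloxy)phenyl]-7-[4-(tert-butyldimethylsilyloxy)phenyl]hept-6-en-3-ol | O[C@H](CC/C=C/c1ccc(O[Si](C)(C)C(C)(C)C)cc1)CCc1ccc(O[Si](C)(C)C(C)(C)C)c(O[Si](C)(C)C(C)(C)C)c1 | intermediate
20 | (3R,6E)-1-[3,4-bis(tert-butyldimethylsilyloxy)phenyl]-7-[4-(tert-butyldimethylsilyloxy)phenyl]hept-6-en-3-yl acetate | CC(=O)O[C@H](CC/C=C/c1ccc(O[Si](C)(C)C(C)(C)C)cc1)CCc1ccc(O[Si](C)(C)C(C)(C)C)c(O[Si](C)(C)C(C)(C)C)c1 | intermediate
21 | (3R,6E)-1-(3,4-dihydroxyphenyl)-7-(4-hydroxyphenyl)hept-6-en-3-yl acetate | CC(=O)O[C@H](CC/C=C/c1ccc(O)cc1)CCc1ccc(O)c(O)c1 | target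

The geometry at the carbinol carbon is the same from 8 to 21; the S/R label switches only where the CIP ranking of the two chains changes.

**Totals**

Total steps: 14. Longest linear sequence: 13 (steps 1–9 and 11–14, from 1).

**Three steps most likely to fail**

Step 5 (asymmetric allylboration). The risks are an ee below about 90% and partial loss of aryl silyl groups in the oxidative work-up; the ee should be checked by Mosher ester or chiral HPLC. The fallback sets out from 3 and comes back at 10. A crossed Claisen condensation of 3 with LiCH2CO2t-Bu (from t-BuOAc and LiN(i-Pr)2, THF, −78 °C) gives tert-butyl 5-[3,4-bis(tert-butyldimethylsilyloxy)phenyl]-3-oxopentanoate F1. Noyori hydrogenation (H2, RuCl2[(S)-BINAP], MeOH, 50 °C) then sets the centre by catalyst control and gives tert-butyl (3S)-5-[3,4-bis(tert-butyldimethylsilyloxy)phenyl]-3-hydroxypentanoate F2. Silylation with TESCl/imidazole gives tert-butyl (3S)-5-[3,4-bis(tert-butyldimethylsilyloxy)phenyl]-3-(triethylsilyloxy)pentanoate F3. Reduction with i-Bu2AlH at −78 °C gives (3S)-5-[3,4-bis(tert-butyldimethylsilyloxy)phenyl]-3-(triethylsilyloxy)pentanal F4. Wittig methylenation (Ph3P=CH2 from Ph3PCH3Br and NaN(SiMe3)2, THF, −78 → 0 °C) gives 10.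

Step 11 (Julia–Kocienski olefination). The risks are an E/Z mixture and self-condensation of the metalated sulfone. The fallback sets out from 12 and 16 and comes back at 18. Dess–Martin oxidation of 12 gives (4S)-6-[3,4-bis(tert-butyldimethylsilyloxy)phenyl]-4-(triethylsilyloxy)hexanal F5. Wittig methylenation gives triethyl{[(3R)-1-[3,4-bis(tert-butyldimethylsilyloxy)phenyl]hept-6-en-3-yl]oxy}silane F6. Methylenation of 16 gives 4-(tert-butyldimethylsilyloxy)styrene F7. Cross-metathesis of F6 with excess F7 (second-generation Grubbs catalyst RuCl2(=CHPh)(PCy3)(H2IMes), CH2Cl2, 40 °C) gives 18 with loss of ethylene; E-selectivity is thermodynamic.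

Step 14 (desilylation beside the acetate). The risks are acetate cleavage or transfer to a phenoxide and catechol oxidation. The fallback sets out from 19 and comes back at 21. Buffered Bu4NF removes all three silyl groups to give 4-[(3R,6E)-3-hydroxy-7-(4-hydroxyphenyl)hept-6-en-1-yl]benzene-1,2-diol F8. Ac2O/pyridine/DMAP gives (3R,6E)-1-(3,4-diacetoxyphenyl)-7-(4-acetoxyphenyl)hept-6-en-3-yl acetate F9. Pyrrolidine (3.1 equiv, THF, 0 °C) aminolyses the three aryl acetates much faster than the secondary alkyl acetate and gives 21.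

**Further compounds**

F1 | step 5 | tert-butyl 5-[3,4-bis(tert-butyldimethylsilyloxy)phenyl]-3-oxopentanoate | CC(C)(C)OC(=O)CC(=O)CCc1ccc(O[Si](C)(C)C(C)(C)C)c(O[Si](C)(C)C(C)(C)C)c1
F2 | step 5 | tert-butyl (3S)-5-[3,4-bis(tert-butyldimethylsilyloxy)phenyl]-3-hydroxypentanoate | O[C@H](CC(=O)OC(C)(C)C)CCc1ccc(O[Si](C)(C)C(C)(C)C)c(O[Si](C)(C)C(C)(C)C)c1
F3 | step 5 | tert-butyl (3S)-5-[3,4-bis(tert-butyldimethylsilyloxy)phenyl]-3-(triethylsilyloxy)pentanoate | CC[Si](CC)(CC)O[C@H](CC(=O)OC(C)(C)C)CCc1ccc(O[Si](C)(C)C(C)(C)C)c(O[Si](C)(C)C(C)(C)C)c1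
F4 | step 5 | (3S)-5-[3,4-bis(tert-butyldimethylsilyloxy)phenyl]-3-(triethylsilyloxy)pentanal | CC[Si](CC)(CC)O[C@H](CC=O)CCc1ccc(O[Si](C)(C)C(C)(C)C)c(O[Si](C)(C)C(C)(C)C)c1
F5 | step 11 | (4S)-6-[3,4-bis(tert-butyldimethylsilyloxy)phenyl]-4-(triethylsilyloxy)hexanal | CC[Si](CC)(CC)O[C@H](CCC=O)CCc1ccc(O[Si](C)(C)C(C)(C)C)c(O[Si](C)(C)C(C)(C)C)c1
F6 | step 11 | triethyl{[(3R)-1-[3,4-bis(tert-butyldimethylsilyloxy)phenyl]hept-6-en-3-yl]oxy}silane | CC[Si](CC)(CC)O[C@H](CCC=C)CCc1ccc(O[Si](C)(C)C(C)(C)C)c(O[Si](C)(C)C(C)(C)C)c1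
F7 | step 11 | 4-(tert-butyldimethylsilyloxy)styrene | C=Cc1ccc(O[Si](C)(C)C(C)(C)C)cc1
F8 | step 14 | 4-[(3R,6E)-3-hydroxy-7-(4-hydroxyphenyl)hept-6-en-1-yl]benzene-1,2-diol | O[C@H](CC/C=C/c1ccc(O)cc1)CCc1ccc(O)c(O)c1
F9 | step 14 | (3R,6E)-1-(3,4-diacetoxyphenyl)-7-(4-acetoxyphenyl)hept-6-en-3-yl acetate | CC(=O)O[C@H](CC/C=C/c1ccc(OC(C)=O)cc1)CCc1ccc(OC(C)=O)c(OC(C)=O)c1
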